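The ten-membered carbocycle C1–C10 is closed last, at C4–C5. C5 is a secondary allylic carbinol attached to C4, the α-carbon of the C3=C4 enoate, so a Nozaki–Hiyama–Kishi addition of a (Z)-α-iodoenoate to a C5 aldehyde forms this bond, the ring and the C5 stereocentre in one operation and tolerates the finished trans-fused α-methylene-γ-lactone (C7, C8, C11, C12, O). The precursor is an open-chain iodoenoate aldehyde with the lactone in place and a chelating PMB ether at C6. Its C6–C7–C8 triad comes from an indium allylation of (S)-citronellal with a six-membered bromomethyl lactone and acyl shift to O8.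

Key step: step 9

Remark: atoms are numbered as in germacranes (ring C1–C10 with the methyl on C10, ester carbon C15 on C4, lactone carbons C11–C13 on C7, lactone oxygen O8 on C8, O5 and O6 on C5 and C6), and the configuration written in the target SMILES (5S,6S,7S,8R,10S; C3=C4 with C2 and C5 cis) is taken as the one wanted.

Step 1
Reactants: 1 (2S)-but-3-ene-1,2-diol
Product: 2 (4S)-4-ethenyl-2-(4-methoxyphenyl)-1,3-dioxolane (either configuration at the acetal carbon)
Conditions: 4-MeOC6H4CH(OMe)2, PPTS (cat.), CH2Cl2, rt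
Reagents that add atoms: 4-methoxybenzaldehyde dimethyl acetal, COC(OC)c1ccc(OC)cc1
Why: Acid-catalysed transacetalisation of the 1,2-diol should give the five-membered p-methoxybenzylidene acetal without touching the future C6 stereocentre, and the new acetal centre is of no consequence because it is reduced in the next step.

Step 2
Reactants: 2 (4S)-4-ethenyl-2-(4-methoxyphenyl)-1,3-dioxolane
Product: 3 (2S)-2-[(4-methoxybenzyl)oxy]but-3-en-1-ol
Conditions: i-Bu2AlH, CH2Cl2, −78 → 0 °C
Reagents that add atoms: none
Why: Reductive opening of the arylidene acetal should be regioselective because aluminium binds the less hindered primary oxygen, whose acetal C–O bond is cleaved and replaced by hydride, which leaves the PMB group on the secondary (C6) oxygen and the primary (C5) hydroxyl free.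

Step 3
Reactants: 3 (2S)-2-[(4-methoxybenzyl)oxy]but-3-en-1-ol; 4 2-(bromomethyl)prop-2-enoic acid
Product: 5 (2S)-2-[(4-methoxybenzyl)oxy]but-3-en-1-yl 2-(bromomethyl)prop-2-enoate
Conditions: DCC, DMAP (2 mol %), CH2Cl2, −20 → 0 °C
Reagents that add atoms: none
Why: Steglich esterification of the unhindered primary alcohol should proceed at low temperature with only a trace of DMAP, so that the allylic bromide is not displaced, and no stereocentre is involved.

Step 4
Reactants: 5 (2S)-2-[(4-methoxybenzyl)oxy]but-3-en-1-yl 2-(bromomethyl)prop-2-enoate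
Product: 6 (5S)-3-(bromomethyl)-5-[(4-methoxybenzyl)oxy]-5,6-dihydro-2H-pyran-2-one
Conditions: second-generation Grubbs catalyst (H2IMes)(PCy3)Cl2Ru=CHPh (5 mol %), CH2Cl2 (5 mM), 40 °C
Reagents that add atoms: none
Why: Ring-closing metathesis between the monosubstituted alkene and the 1,1-disubstituted acrylate should close the six-membered α-substituted unsaturated lactone with loss of ethene, the ruthenium carbene tolerating the allylic bromide and the PMB ether.

Step 5
Reactants: 6 (5S)-3-(bromomethyl)-5-[(4-methoxybenzyl)oxy]-5,6-dihydro-2H-pyran-2-one; 7 (S)-citronellal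
Product: 9 hydroxy γ-lactone (4S,5R)-5-[(2S)-2,6-dimethylhept-5-en-1-yl]-4-{(1S)-2-hydroxy-1-[(4-methoxybenzyl)oxy]ethyl}-3-methylidenedihydrofuran-2(3H)-one, via δ-lactone carbinol 8 (not isolated)
Conditions: In powder, THF/H2O (1:1), rt; then CSA (10 mol %), CH2Cl2, rt
Reagents that add atoms: none
Why: In this Barbier-type indium allylation of a cyclic 2-(bromomethyl)enoate the allylindium should attack the aldehyde through its γ-carbon C7 on the ring face trans to the adjacent C6–OPMB group and through a chair Zimmerman–Traxler transition state in which the ring holds C6 trans to CH2–In, which sets C7 (S) and C8 (R) with O8 anti to C6, and acid-catalysed acyl transfer from the primary O5 to O8 should then give the more stable trans-fused five-membered lactone and free the C5 hydroxyl; a five-membered bromomethyl butenolide adding to a C6 aldehyde through the same closed transition state would give the C6 epimer, which is why C6 is placed inside the ring of the reagent.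

Step 6
Reactants: 9 hydroxy γ-lactone
Product: 10 hydroxy aldehyde (4S)-4-methyl-5-[(2R,3S)-3-{(1S)-2-hydroxy-1-[(4-methoxybenzyl)oxy]ethyl}-4-methylidene-5-oxotetrahydrofuran-2-yl]pentanal
Conditions: O3, CH2Cl2/MeOH (4:1), Sudan Red 7B, −78 °C; then Me2S, −78 °C → rt
Reagents that add atoms: ozone, [O-][O+]=O
Why: Ozonolysis with reductive work-up should cleave only the electron-rich trisubstituted alkene, which reacts far faster than the electron-poor methylene lactone or the anisyl ring, the dye end-point preventing over-oxidation.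

Step 7
Reactants: 10 hydroxy aldehyde
Product: 11 methyl (2Z,6S)-7-[(2R,3S)-3-{(1S)-2-hydroxy-1-[(4-methoxybenzyl)oxy]ethyl}-4-methylidene-5-oxotetrahydrofuran-2-yl]-2-iodo-6-methylhept-2-enoate
Conditions: Ph3P=CHCO2Me, NIS, CH2Cl2, −20 °C; then 10, −20 °C → rt
Reagents that add atoms: methyl (triphenylphosphoranylidene)acetate, COC(=O)C=P(c1ccccc1)(c1ccccc1)c1ccccc1; N-iodosuccinimide, O=C1CCC(=O)N1I
Why: Wittig olefination with the stabilised α-iodo ylide, made beforehand by iodination of the ester ylide, should give the α-iodoenoate with the ester trans and the iodine cis to the C2 chain (Z), as in other stabilised-ylide olefinations, under non-basic conditions that leave the free C5 hydroxyl and the methylene lactone alone.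

Step 8
Reactants: 11 iodoenoate alcohol
Product: 12 methyl (2Z,6S)-2-iodo-7-[(2R,3S)-3-{(1S)-1-[(4-methoxybenzyl)oxy]-2-oxoethyl}-4-methylidene-5-oxotetrahydrofuran-2-yl]-6-methylhept-2-enoate
Conditions: Dess–Martin periodinane, CH2Cl2, 0 °C → rt
Reagents that add atoms: none
Why: Dess–Martin oxidation should convert the primary alcohol into the α-alkoxy aldehyde under near-neutral conditions that neither epimerise C6 nor affect the PMB ether, the iodoalkene or the methylene lactone, and the aldehyde is used at once.

Step 9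
Reactants: 12 iodoenoate aldehyde
Product: 13 (3E,5S,6S,7S,8R,10S)-5-hydroxy-6-[(4-methoxybenzyl)oxy]-15-methoxy-15-oxogermacra-3,11(13)-dien-12,8-olide
Conditions: CrCl2 (15 equiv), NiCl2 (0.15 equiv), degassed DMSO/THF (3:1), 2 mM, slow addition of 12, rt
Reagents that add atoms: none
Why: In this Nozaki–Hiyama–Kishi reaction zerovalent nickel, formed from NiCl2 by divalent chromium, inserts into the C4–I bond, the alkenyl group passes to trivalent chromium, and the alkenylchromium adds to the C5 aldehyde while ignoring the ester, the enoate and the lactone. The closest known reaction type is the intramolecular nickel/chromium-mediated coupling of alkenyl iodides with aldehydes used to close medium and large carbocycles. The ten-membered ring closes by a 10-exo-trig addition that forms C4–C5 with both carbons in the ring, and high dilution with slow addition should suppress intermolecular coupling. The new C5 stereocentre (S, hydroxyl syn to C6–OPMB) should be set by chelation of chromium between the aldehyde oxygen and the PMB ether oxygen, so that C4 approaches the face turned away from C7, within the conformation imposed by the trans-fused lactone. The step needs retention of the alkene geometry, which the configurationally stable alkenylchromium secures (iodine cis to C2 becomes C5 cis to C2), and it needs the syn C5/C6 diastereomer, which the chelating ether at C6 is placed to secure.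

Step 10
Reactants: 13 macrocyclic carbinol
Product: 14 (3E,5S,6S,7S,8R,10S)-6-[(4-methoxybenzyl)oxy]-15-methoxy-15-oxo-5-(triethylsilyloxy)germacra-3,11(13)-dien-12,8-olide
Conditions: Et3SiOTf, 2,6-lutidine, CH2Cl2, −78 °C
Reagents that add atoms: triethylsilyl trifluoromethanesulfonate, CC[Si](CC)(CC)OS(=O)(=O)C(F)(F)F
Why: Silylation of the hindered secondary allylic alcohol with the reactive silyl triflate and a non-nucleophilic base should mask O5 so that only O6 is acylated later.

Step 11
Reactants: 14 silyl ether
Product: 15 (3E,5S,6S,7R,8R,10S)-6-hydroxy-15-methoxy-15-oxo-5-(triethylsilyloxy)germacra-3,11(13)-dien-12,8-olide (same geometry at C7; the descriptor changes by priority only)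
Conditions: DDQ, CH2Cl2/pH 7 phosphate buffer (10:1), 0 °C → rt
Reagents that add atoms: none
Why: Oxidative PMB cleavage by DDQ (hydride abstraction to the oxocarbenium ion, then hydrolysis) in buffered wet dichloromethane should leave the silyl ether, both esters and both electron-poor alkenes untouched.

Step 12
Reactants: 15 C6 alcohol; 16 angelic acid
Product: 18 (3E,5S,6S,7S,8R,10S)-6-[(2Z)-2-methylbut-2-enoyloxy]-15-methoxy-15-oxo-5-(triethylsilyloxy)germacra-3,11(13)-dien-12,8-olide, via angelic 2,4,6-trichlorobenzoic anhydride 17 (not isolated)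
Conditions: 16, 2,4,6-trichlorobenzoyl chloride, Et3N, toluene, rt; then 15, 75 °C
Reagents that add atoms: none
Why: Yamaguchi-type esterification through the mixed anhydride without a nucleophilic catalyst, the established way to make hindered angelates, should acylate O6 at the less hindered angeloyl carbonyl while avoiding the conjugate addition–elimination that turns angelate into tiglate.

Step 13
Reactants: 18 angelate silyl ether
Product: 19 CNP0552150.1, (3E,5S,6S,7S,8R,10S)-5-hydroxy-6-[(2Z)-2-methylbut-2-enoyloxy]-15-methoxy-15-oxogermacra-3,11(13)-dien-12,8-olide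
Conditions: HF·pyridine, pyridine, THF, 0 °C → rt
Reagents that add atoms: none
Why: Buffered HF·pyridine should cleave the triethylsilyl ether by fluoride attack at silicon under mildly acidic conditions that do not cause acyl migration from O6 to O5, ester cleavage or addition to the methylene lactone.

Compound list
1 | (2S)-but-3-ene-1,2-diol | C=C[C@H](O)CO | starting material
2 | (4S)-4-ethenyl-2-(4-methoxyphenyl)-1,3-dioxolane | C=C[C@H]1COC(c2ccc(OC)cc2)O1 | intermediate
3 | (2S)-2-[(4-methoxybenzyl)oxy]but-3-en-1-ol | C=C[C@H](OCc1ccc(OC)cc1)CO | intermediate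
4 | 2-(bromomethyl)prop-2-enoic acid | C=C(CBr)C(=O)O | starting material
5 | (2S)-2-[(4-methoxybenzyl)oxy]but-3-en-1-yl 2-(bromomethyl)prop-2-enoate | C=C(CBr)C(=O)OC[C@@H](OCc1ccc(OC)cc1)C=C | intermediate
6 | (5S)-3-(bromomethyl)-5-[(4-methoxybenzyl)oxy]-5,6-dihydro-2H-pyran-2-one | BrCC1=C[C@H](OCc2ccc(OC)cc2)COC1=O | intermediate
7 | (S)-citronellal, (3S)-3,7-dimethyloct-6-enal | O=CC[C@@H](C)CCC=C(C)C | starting material
8 | δ-lactone carbinol, (4S,5S)-4-[(1R,3S)-1-hydroxy-3,7-dimethyloct-6-en-1-yl]-5-[(4-methoxybenzyl)oxy]-3-methylidenetetrahydro-2H-pyran-2-one | C=C1C(=O)OC[C@@H](OCc2ccc(OC)cc2)[C@@H]1[C@H](O)C[C@@H](C)CCC=C(C)C | intermediate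
9 | hydroxy γ-lactone, (4S,5R)-5-[(2S)-2,6-dimethylhept-5-en-1-yl]-4-{(1S)-2-hydroxy-1-[(4-methoxybenzyl)oxy]ethyl}-3-methylidenedihydrofuran-2(3H)-one | C=C1C(=O)O[C@H](C[C@@H](C)CCC=C(C)C)[C@H]1[C@H](OCc2ccc(OC)cc2)CO | intermediate
10 | hydroxy aldehyde, (4S)-4-methyl-5-[(2R,3S)-3-{(1S)-2-hydroxy-1-[(4-methoxybenzyl)oxy]ethyl}-4-methylidene-5-oxotetrahydrofuran-2-yl]pentanal | C=C1C(=O)O[C@H](C[C@@H](C)CCC=O)[C@H]1[C@H](OCc2ccc(OC)cc2)CO | intermediate
11 | iodoenoate alcohol, methyl (2Z,6S)-7-[(2R,3S)-3-{(1S)-2-hydroxy-1-[(4-methoxybenzyl)oxy]ethyl}-4-methylidene-5-oxotetrahydrofuran-2-yl]-2-iodo-6-methylhept-2-enoate | C=C1C(=O)O[C@H](C[C@@H](C)CC/C=C(/C(=O)OC)I)[C@H]1[C@H](OCc2ccc(OC)cc2)CO | intermediate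
12 | iodoenoate aldehyde, methyl (2Z,6S)-2-iodo-7-[(2R,3S)-3-{(1S)-1-[(4-methoxybenzyl)oxy]-2-oxoethyl}-4-methylidene-5-oxotetrahydrofuran-2-yl]-6-methylhept-2-enoate | C=C1C(=O)O[C@H](C[C@@H](C)CC/C=C(/C(=O)OC)I)[C@H]1[C@H](OCc2ccc(OC)cc2)C=O | intermediate
13 | macrocyclic carbinol, (3E,5S,6S,7S,8R,10S)-5-hydroxy-6-[(4-methoxybenzyl)oxy]-15-methoxy-15-oxogermacra-3,11(13)-dien-12,8-olide | C=C1C(=O)O[C@@H]2C[C@@H](C)CC/C=C(/C(=O)OC)[C@H](O)[C@@H](OCc3ccc(OC)cc3)[C@@H]12 | intermediate
14 | 5-O-triethylsilyl ether of 13 (5S,6S,7S,8R,10S) | C=C1C(=O)O[C@@H]2C[C@@H](C)CC/C=C(/C(=O)OC)[C@H](O[Si](CC)(CC)CC)[C@@H](OCc3ccc(OC)cc3)[C@@H]12 | intermediate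
15 | C6 alcohol, (3E,5S,6S,7R,8R,10S)-6-hydroxy-15-methoxy-15-oxo-5-(triethylsilyloxy)germacra-3,11(13)-dien-12,8-olide | C=C1C(=O)O[C@@H]2C[C@@H](C)CC/C=C(/C(=O)OC)[C@H](O[Si](CC)(CC)CC)[C@@H](O)[C@@H]12 | intermediate
16 | angelic acid, (2Z)-2-methylbut-2-enoic acid | OC(=O)/C(C)=C\C | starting material
17 | angelic 2,4,6-trichlorobenzoic anhydride | C/C=C(/C)C(=O)OC(=O)c1c(Cl)cc(Cl)cc1Cl | intermediate
18 | angelate silyl ether, (3E,5S,6S,7S,8R,10S)-6-[(2Z)-2-methylbut-2-enoyloxy]-15-methoxy-15-oxo-5-(triethylsilyloxy)germacra-3,11(13)-dien-12,8-olide | C=C1C(=O)O[C@@H]2C[C@@H](C)CC/C=C(/C(=O)OC)[C@H](O[Si](CC)(CC)CC)[C@@H](OC(=O)/C(C)=C\C)[C@@H]12 | intermediate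
19 | CNP0552150.1, (3E,5S,6S,7S,8R,10S)-5-hydroxy-6-[(2Z)-2-methylbut-2-enoyloxy]-15-methoxy-15-oxogermacra-3,11(13)-dien-12,8-olide | C=C1C(=O)O[C@@H]2C[C@@H](C)CC/C=C(/C(=O)OC)[C@H](O)[C@@H](OC(=O)/C(C)=C\C)[C@@H]12 | target

Total step count: 13.
Longest linear sequence: 13 steps (1 to 19); compounds 4, 7 and 16 enter as purchased materials.

Steps most likely to fail

Step 9. The ring closure may show poor facial selectivity at C5, because ring strain in the ten-membered transition state can override chelation by the C6 ether and favour the C5 epimer. The fallback sets out from 12, whose cyclisation would then give mainly the (5R)-epimeric carbinol F1. This is oxidised with Dess–Martin periodinane to the C5 ketone F2, an alkylidene β-keto ester. The ketone is reduced 1,2-selectively under reagent control with catecholborane and (S)-1-methyl-3,3-diphenyltetrahydro-1H,3H-pyrrolo[1,2-c][1,3,2]oxazaborole (Corey–Bakshi–Shibata reduction, the alkenyl group acting as the large substituent). This corrects the stereocentre by oxidation and reduction and comes back to the route at 13.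

Step 5. The organoindium may add with poor γ-regioselectivity or with eroded trans/anti selectivity in the aqueous Barbier medium, and the acyl shift may stall. The fallback sets out from 6, which is converted by copper-mediated SN2′ borylation (B2pin2, CuCl, KOAc, DMF, rt) into the allyl pinacolboronate F3. Thermal allylboration of 7 in toluene at 80 °C passes through a rigorously closed six-membered transition state of the same topology. After aqueous work-up and treatment with CSA in CH2Cl2 it comes back to the route at 9.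

Step 12. The activated angeloyl unit may isomerise to the tiglate, or the hindered O6 may fail to acylate. The fallback sets out from 15, which is esterified (DCC, DMAP, CH2Cl2) with 2-[bis(2,2,2-trifluoroethoxy)phosphoryl]propanoic acid to give the phosphonopropanoate ester F4. Still–Gennari olefination with acetaldehyde (KN(SiMe3)2, 18-crown-6, THF, −78 °C) then builds the (Z)-2-methylbut-2-enoate on the molecule and comes back to the route at 18.

Further compounds
F1 | step 9 | (5R)-epimer of 13, (3E,5R,6S,7S,8R,10S)-5-hydroxy-6-[(4-methoxybenzyl)oxy]-15-methoxy-15-oxogermacra-3,11(13)-dien-12,8-olide | C=C1C(=O)O[C@@H]2C[C@@H](C)CC/C=C(/C(=O)OC)[C@@H](O)[C@@H](OCc3ccc(OC)cc3)[C@@H]12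
F2 | step 9 | C5 ketone, (3E,6S,7S,8R,10S)-6-[(4-methoxybenzyl)oxy]-15-methoxy-5,15-dioxogermacra-3,11(13)-dien-12,8-olide | C=C1C(=O)O[C@@H]2C[C@@H](C)CC/C=C(/C(=O)OC)C(=O)[C@@H](OCc3ccc(OC)cc3)[C@@H]12
F3 | step 5 | (5S)-5-[(4-methoxybenzyl)oxy]-3-[(4,4,5,5-tetramethyl-1,3,2-dioxaborolan-2-yl)methyl]-5,6-dihydro-2H-pyran-2-one | CC1(C)OB(CC2=C[C@H](OCc3ccc(OC)cc3)COC2=O)OC1(C)C
F4 | step 12 | 6-O-{2-[bis(2,2,2-trifluoroethoxy)phosphoryl]propanoyl} derivative of 15 | C=C1C(=O)O[C@@H]2C[C@@H](C)CC/C=C(/C(=O)OC)[C@H](O[Si](CC)(CC)CC)[C@@H](OC(=O)C(C)P(=O)(OCC(F)(F)F)OCC(F)(F)F)[C@@H]12
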